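**Retrosynthetic overview**
1. Cut the C2–C1′ bond of corymbosin. Chromone C2 is the latent aroyl carbon and the enone β-carbon, so it is an acceptor by nature. Here it serves as the donor: a C2-zincated chromone, which is a metalated enol ether (masked acyl anion / β-acylvinyl anion). The partner is the acceptor C–I carbon of 5-iodo-1,2,3-trimethoxybenzene.
2. The donor is made by direct C2–H metalation of unprotected 5-hydroxy-7-methoxychromone. Its magnesium phenoxide chelate steers the base, so no protecting group or late demethylation is needed.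
3. 5-Hydroxy-7-methoxychromone ⇒ 2′,6′-dihydroxy-4′-methoxyacetophenone + one carbon from DMF-DMA.
4. Ring order: rings A and B are bought, the pyranone ring C is closed first (step 1), and ring B is attached last (step 2).

**Assumption:** corymbosin is a planar, achiral flavone with no stereocentre or stereogenic axis. "Single enantiomer" therefore needs no stereocontrol, and the SMILES carries no stereodescriptors.

**Step 1**
Reactants: 1 1-(2,6-dihydroxy-4-methoxyphenyl)ethan-1-one (2′,6′-dihydroxy-4′-methoxyacetophenone)
Product: 3 5-hydroxy-7-methoxy-4H-chromen-4-one, via enaminone 2 (not isolated)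
Conditions: DMF-DMA (1.3 equiv), PhMe, 90 °C, 3 h; evaporate; conc. HCl, CH2Cl2, 40 °C, 1 h
Reagents that add atoms: N,N-dimethylformamide dimethyl acetal (DMF-DMA), COC(OC)N(C)C
Why: In this enaminone chromone synthesis, amide-acetal condensation at the acidic acetyl CH3 gives the push–pull enaminone 2, acid then drives intramolecular oxa-Michael addition and β-elimination of Me2NH, the two ortho-OH groups are equivalent so only one chromone can form, and no stereocentre is created.

**Step 2**
Reactants: 3 5-hydroxy-7-methoxy-4H-chromen-4-one; 4 5-iodo-1,2,3-trimethoxybenzene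
Product: 8 corymbosin (5-hydroxy-7-methoxy-2-(3,4,5-trimethoxyphenyl)-4H-chromen-4-one), via chloromagnesium phenoxide 5 (not isolated), via C2-zinc reagent 6 (not isolated), via corymbosin chloromagnesium salt 7 (not isolated)
Conditions: MeMgCl (1.0 equiv), THF, −20 °C, 15 min; MgCl2 (1.0 equiv), TMPZnCl·LiCl (1.3 equiv), −20 → 25 °C, 2 h; 4 (0.9 equiv), Pd(dba)2 (3 mol %), P(2-furyl)3 (6 mol %), 50 °C, 6 h; 1 M HCl work-up
Reagents that add atoms: none
Why: Proposed new method: MeMgCl turns the acidic 5-OH into a ClMg phenoxide whose six-membered chelate to the C4 carbonyl acts as a built-in Lewis acid (reinforced by MgCl2) that blocks carbonyl-directed C3 metalation and acidifies C2–H, so TMPZnCl·LiCl should zincate C2 to give 6, in which the normally electrophilic C2 is the donor (metalated enol ether = masked aroyl anion / β-acylvinyl anion), and a Pd(0)-catalysed Negishi cross-coupling then joins it to the likewise electrophilic C–I carbon of 4; the closest known reaction types are the Lewis-acid-triggered C2 TMP-zincation/Negishi arylation of O-alkylated chromones and the metalation of phenols pre-deprotonated with MeMgCl/LiCl, and no stereocentre is formed.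

**Compound list**
1 | 1-(2,6-dihydroxy-4-methoxyphenyl)ethan-1-one | CC(=O)c1c(O)cc(OC)cc1O | starting material
2 | (E)-1-(2,6-dihydroxy-4-methoxyphenyl)-3-(dimethylamino)prop-2-en-1-one | CN(C)/C=C/C(=O)c1c(O)cc(OC)cc1O | intermediate
3 | 5-hydroxy-7-methoxy-4H-chromen-4-one | COc1cc(O)c2c(=O)ccoc2c1 | intermediate
4 | 5-iodo-1,2,3-trimethoxybenzene | COc1cc(I)cc(OC)c1OC | starting material
5 | chloromagnesium 7-methoxy-4-oxo-4H-chromen-5-olate | COc1cc(O[Mg]Cl)c2c(=O)ccoc2c1 | intermediate
6 | [5-(chloromagnesiooxy)-7-methoxy-4-oxo-4H-chromen-2-yl]zinc chloride | COc1cc(O[Mg]Cl)c2c(=O)cc([Zn]Cl)oc2c1 | intermediate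
7 | chloromagnesium 7-methoxy-4-oxo-2-(3,4,5-trimethoxyphenyl)-4H-chromen-5-olate | COc1cc(O[Mg]Cl)c2c(=O)cc(-c3cc(OC)c(OC)c(OC)c3)oc2c1 | intermediate
8 | corymbosin, 5-hydroxy-7-methoxy-2-(3,4,5-trimethoxyphenyl)-4H-chromen-4-one | COc1cc(O)c2c(=O)cc(-c3cc(OC)c(OC)c(OC)c3)oc2c1 | target

**Total step count:** 2. **Longest linear sequence:** 2 (1 → 3 → 8).

**Most likely to fail.** The route has only two steps, so the three weak points are the two stages of step 2 and step 1.

Risk 1, step 2, metalation stage. The anionic phenoxide may lower the C2–H acidity, may let zinc go to C3, or may precipitate. An aliquot quenched with D2O shows the site of metalation.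
- The fallback sets out from 3 and comes back at 8. It runs the same C2-donor coupling on a neutral substrate.
- 3 is O-methylated (MeI, K2CO3, DMF, 60 °C) to 5,7-dimethoxy-4H-chromen-4-one F1.
- TMPZnCl·LiCl/MgCl2 in THF converts this into (5,7-dimethoxy-4-oxo-4H-chromen-2-yl)zinc chloride F2.
- Negishi coupling with 4 gives 5,7-dimethoxy-2-(3,4,5-trimethoxyphenyl)-4H-chromen-4-one F3.
- BCl3 (1.2 equiv, CH2Cl2, −78 → 0 °C) cleaves only the peri 5-OMe through the carbonyl-chelated 5-O-dichloroboryl flavone F4, and aqueous work-up releases 8.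
- The B-ring 4′-OMe is the next most labile ether, so the amount of BCl3 and the temperature are kept low.

Risk 2, step 2, coupling stage. The doubly metalated 6 may transmetalate to palladium slowly and be lost by protodezincation or homocoupling.
- The fallback sets out from 6 and comes back at 8. It separates the metalation from the C–C bond formation by isolating a storable C2 donor.
- 6 is quenched with Bu3SnCl to the chloromagnesium 7-methoxy-4-oxo-2-(tributylstannyl)-4H-chromen-5-olate F5.
- Saturated NH4Cl work-up gives 5-hydroxy-7-methoxy-2-(tributylstannyl)-4H-chromen-4-one F6, which is purified on Et3N-deactivated silica.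
- F6 is an α-alkoxyvinylstannane, a class long used as acyl-anion equivalents. Stille coupling with 4 (Pd2(dba)3, AsPh3, cat. CuI, DMF, 50 °C) gives 8.

Risk 3, step 1. DMF-DMA can O-methylate a free phenol, and the dihydroxy enaminone may cyclise incompletely.
- The fallback sets out from 1 and comes back at 3. It brings in the C1 unit by a crossed Claisen formylation instead of an amide acetal.
- NaH (4 equiv) and ethyl formate in THF (0 → 25 °C), followed by an acid quench, give the cyclic hemiacetal 2,5-dihydroxy-7-methoxychroman-4-one F7. It is racemic and its labile stereocentre is lost in the next operation.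
- Catalytic p-TsOH in PhMe at 80 °C dehydrates F7 to 3.

**Further compounds**
F1 | step 2 | 5,7-dimethoxy-4H-chromen-4-one | COc1cc(OC)c2c(=O)ccoc2c1
F2 | step 2 | (5,7-dimethoxy-4-oxo-4H-chromen-2-yl)zinc chloride | COc1cc(OC)c2c(=O)cc([Zn]Cl)oc2c1
F3 | step 2 | 5,7-dimethoxy-2-(3,4,5-trimethoxyphenyl)-4H-chromen-4-one | COc1cc(OC)c2c(=O)cc(-c3cc(OC)c(OC)c(OC)c3)oc2c1
F4 | step 2 | 5-(dichloroboryloxy)-7-methoxy-2-(3,4,5-trimethoxyphenyl)-4H-chromen-4-one | COc1cc(OB(Cl)Cl)c2c(=O)cc(-c3cc(OC)c(OC)c(OC)c3)oc2c1
F5 | step 2 | chloromagnesium 7-methoxy-4-oxo-2-(tributylstannyl)-4H-chromen-5-olate | CCCC[Sn](CCCC)(CCCC)c1cc(=O)c2c(O[Mg]Cl)cc(OC)cc2o1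
F6 | step 2 | 5-hydroxy-7-methoxy-2-(tributylstannyl)-4H-chromen-4-one | CCCC[Sn](CCCC)(CCCC)c1cc(=O)c2c(O)cc(OC)cc2o1
F7 | step 1 | 2,5-dihydroxy-7-methoxychroman-4-one (racemic hemiacetal) | COc1cc(O)c2C(=O)CC(O)Oc2c1
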